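The plan rests on making the 2-pyranone ring (O1, C2–C6) last, through its enol-lactone bond O1–C6. Because the C7 carbinol sits directly on ring carbon C6, C5–C6 can be carried as an alkyne with C7 as a propargylic silyl ether. In one operation, gold-triggered 6-endo attack of the tert-butyl ester carbonyl oxygen on C6, with loss of 2-methylpropene, turns acyclic 26 into 4-hydroxy-3-methyl-2-pyranone 29 without base. Precursor 26 is a tert-butyl 2-methyl-3-oxoalk-4-ynoate bearing the bis-silylated C7–C15 chain, whose stereocentres come from an Evans aldol (C10, C11), a [2,3]-Wittig shift relaying C10 to C7 and C8, and a CBS reduction (C14).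

Key step: step 14

Remark: locants are those of the target (ring O1, C2–C6; side chain C7–C15); 1, 7, 12 and 23 are taken to be catalogue reagents; 25 and 26 are carried as epimer mixtures at centres that end up sp2.

Step 1
Reactants: 1 (R)-4-benzyl-3-propanoyl-1,3-oxazolidin-2-one; 2 tiglic aldehyde [(E)-2-methylbut-2-enal]
Product: 5 (R)-4-benzyl-3-[(2R,3R,4E)-3-hydroxy-2,4-dimethylhex-4-enoyl]-1,3-oxazolidin-2-one, via dibutylboron Z-enolate 3 (not isolated), via dibutylboron aldolate 4 (not isolated)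
Conditions: Bu2BOTf, iPr2NEt, CH2Cl2, 0 °C; 2, −78 → 0 °C; then pH 7 buffer, MeOH, H2O2
Reagents that add atoms: none
Why: Evans syn-aldol reaction: the Z-boron enolate 3 adds to 2 through a closed Zimmerman–Traxler chair in which the benzyl group of the (R)-auxiliary blocks one enolate face, so C10 and C11 should be set together as the (2R,3R) syn pair under auxiliary control.

Step 2
Reactants: 5 (R)-4-benzyl-3-[(2R,3R,4E)-3-hydroxy-2,4-dimethylhex-4-enoyl]-1,3-oxazolidin-2-one
Product: 6 (2R,3R,4E)-3-hydroxy-N-methoxy-N,2,4-trimethylhex-4-enamide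
Conditions: MeNH(OMe)·HCl, AlMe3, CH2Cl2, −10 °C → rt; aq. KNaC4H4O6
Reagents that add atoms: N,O-dimethylhydroxylamine hydrochloride, CNOC.Cl
Why: Aluminium-amide transamidation: the amide made in the flask from AlMe3 and the amine salt attacks the exocyclic imide carbonyl, helped by the neighbouring aluminium alkoxide, and should release the auxiliary without touching C10 or C11.

Step 3
Reactants: 6 (2R,3R,4E)-3-hydroxy-N-methoxy-N,2,4-trimethylhex-4-enamide; 7 3-bromo-1-(trimethylsilyl)prop-1-yne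
Product: 9 (2R,3R,4E)-N-methoxy-N,2,4-trimethyl-3-{[3-(trimethylsilyl)prop-2-yn-1-yl]oxy}hex-4-enamide, via sodium alkoxide 8 (not isolated)
Conditions: NaH, THF/DMF, 0 °C; then 7, Bu4NI (cat.), 0 °C → rt
Reagents that add atoms: none
Why: Williamson ether synthesis: the sodium alkoxide is trapped at 0 °C by the reactive propargylic bromide (iodide catalysis), which should outpace retro-aldol cleavage because an amide enolate is a poor leaving group.

Step 4
Reactants: 9 (2R,3R,4E)-N-methoxy-N,2,4-trimethyl-3-{[3-(trimethylsilyl)prop-2-yn-1-yl]oxy}hex-4-enamide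
Product: 11 (2R,3R,4E)-2,4-dimethyl-3-{[3-(trimethylsilyl)prop-2-yn-1-yl]oxy}hex-4-enal, via aluminium hemiaminal 10 (not isolated)
Conditions: iBu2AlH, THF, −78 °C; aq. KNaC4H4O6
Reagents that add atoms: none
Why: Hydride reduction of an N-methoxy-N-methylamide: the chelated tetrahedral adduct 10 is stable at −78 °C and collapses to the aldehyde only on work-up, so over-reduction and epimerisation at C11 should not occur.

Step 5
Reactants: 11 (2R,3R,4E)-2,4-dimethyl-3-{[3-(trimethylsilyl)prop-2-yn-1-yl]oxy}hex-4-enal; 12 3-(triphenyl-λ5-phosphanylidene)butan-2-one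
Product: 13 (3E,5S,6R,7E)-3,5,7-trimethyl-6-{[3-(trimethylsilyl)prop-2-yn-1-yl]oxy}nona-3,7-dien-2-one
Conditions: toluene, 90 °C
Reagents that add atoms: none
Why: Wittig olefination: the ketone-stabilised ylide reacts under neutral conditions and, as usual for stabilised α-methyl ylides, should give the E-trisubstituted C12=C13 enone without disturbing C11 or the alkynylsilane.

Step 6
Reactants: 13 (3E,5S,6R,7E)-3,5,7-trimethyl-6-{[3-(trimethylsilyl)prop-2-yn-1-yl]oxy}nona-3,7-dien-2-one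
Product: 14 (2R,3E,5S,6R,7E)-3,5,7-trimethyl-6-{[3-(trimethylsilyl)prop-2-yn-1-yl]oxy}nona-3,7-dien-2-ol
Conditions: (S)-2-methyl-CBS-oxazaborolidine, catecholborane, toluene, −78 °C
Reagents that add atoms: none
Why: Corey–Bakshi–Shibata reduction: with the α-methylalkenyl group as the large and the methyl group as the small ketone substituent, the (S)-oxazaborolidine should direct hydride to the face that gives the (R)-carbinol at C14 under catalyst control, and catecholborane at −78 °C should leave the alkenes and the alkyne untouched.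

Step 7
Reactants: 14 (2R,3E,5S,6R,7E)-3,5,7-trimethyl-6-{[3-(trimethylsilyl)prop-2-yn-1-yl]oxy}nona-3,7-dien-2-ol
Product: 15 (2R,3E,5S,6R,7E)-2-[(tert-butyldimethylsilyl)oxy]-3,5,7-trimethyl-6-{[3-(trimethylsilyl)prop-2-yn-1-yl]oxy}nona-3,7-diene
Conditions: TBSCl, imidazole, DMF, rt
Reagents that add atoms: tert-butyldimethylsilyl chloride, CC(C)(C)[Si](C)(C)Cl
Why: Routine silylation of a secondary allylic alcohol, which masks C14–OH before the organolithium step.

Step 8
Reactants: 15 (2R,3E,5S,6R,7E)-2-[(tert-butyldimethylsilyl)oxy]-3,5,7-trimethyl-6-{[3-(trimethylsilyl)prop-2-yn-1-yl]oxy}nona-3,7-diene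
Product: 17 (3S,4S,5E,7R,8E,10R)-10-[(tert-butyldimethylsilyl)oxy]-4,5,7,9-tetramethyl-1-(trimethylsilyl)undeca-5,8-dien-1-yn-3-ol, via α-lithio ether 16 (not isolated)
Conditions: n-BuLi, THF, −78 °C; aq. NH4Cl
Reagents that add atoms: none
Why: [2,3]-Wittig rearrangement: lithiation at the O–CH2 group between oxygen and alkyne gives 16, which should rearrange through a five-membered envelope with the C11 substituent pseudo-equatorial (E C9=C10) and the silylalkynyl group exo, so that the (10R) ether centre is relayed suprafacially to (8S) and the E geometry of the C8=C9 alkene translates into the anti (7S) carbinol as the C7–C8 bond forms.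

Step 9
Reactants: 17 (3S,4S,5E,7R,8E,10R)-10-[(tert-butyldimethylsilyl)oxy]-4,5,7,9-tetramethyl-1-(trimethylsilyl)undeca-5,8-dien-1-yn-3-ol
Product: 18 (3S,4S,5E,7R,8E,10R)-3,10-bis[(tert-butyldimethylsilyl)oxy]-4,5,7,9-tetramethyl-1-(trimethylsilyl)undeca-5,8-dien-1-yne
Conditions: TBSOTf, 2,6-lutidine, CH2Cl2, −78 → 0 °C
Reagents that add atoms: tert-butyldimethylsilyl trifluoromethanesulfonate, CC(C)(C)[Si](C)(C)OS(=O)(=O)C(F)(F)F
Why: Silyl triflate with 2,6-lutidine silylates the hindered propargylic alcohol under non-nucleophilic conditions that leave the C–Si bond of the alkyne intact.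

Step 10
Reactants: 18 (3S,4S,5E,7R,8E,10R)-3,10-bis[(tert-butyldimethylsilyl)oxy]-4,5,7,9-tetramethyl-1-(trimethylsilyl)undeca-5,8-dien-1-yne
Product: 19 (3S,4S,5E,7R,8E,10R)-3,10-bis[(tert-butyldimethylsilyl)oxy]-4,5,7,9-tetramethylundeca-5,8-dien-1-yne
Conditions: K2CO3, MeOH, rt
Reagents that add atoms: none
Why: Methanolysis of the C(sp)–Si bond under mild carbonate catalysis is selective for the alkynylsilane, because both silyl ethers are stable to K2CO3 in methanol.

Step 11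
Reactants: 19 (3S,4S,5E,7R,8E,10R)-3,10-bis[(tert-butyldimethylsilyl)oxy]-4,5,7,9-tetramethylundeca-5,8-dien-1-yne
Product: 22 (4S,5S,6E,8R,9E,11R)-4,11-bis[(tert-butyldimethylsilyl)oxy]-5,6,8,10-tetramethyldodeca-6,9-dien-2-ynal, via lithium acetylide 20 (not isolated), via lithium hemiaminal alkoxide 21 (not isolated)
Conditions: n-BuLi, THF, −78 °C; DMF, −78 → 0 °C; inverse quench into cold aq. KH2PO4
Reagents that add atoms: N,N-dimethylformamide, CN(C)C=O
Why: Formylation of a terminal alkyne: lithium acetylide 20 adds to DMF to give hemiaminal alkoxide 21, and inverse quenching into phosphate buffer should release the ynal without conjugate addition of the liberated amine.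

Step 12
Reactants: 22 (4S,5S,6E,8R,9E,11R)-4,11-bis[(tert-butyldimethylsilyl)oxy]-5,6,8,10-tetramethyldodeca-6,9-dien-2-ynal; 23 tert-butyl propanoate
Product: 25 tert-butyl (6S,7S,8E,10R,11E,13R)-6,13-bis[(tert-butyldimethylsilyl)oxy]-3-hydroxy-2,7,8,10,12-pentamethyltetradeca-8,11-dien-4-ynoate (epimer mixture at C2 and C3 of the ester chain), via lithium ester enolate 24 (not isolated)
Conditions: 23, LiN(iPr)2, THF, −78 °C; then 22, −78 °C; aq. NH4Cl
Reagents that add atoms: none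
Why: Aldol addition of a lithium ester enolate: 24 adds 1,2 to the non-enolisable ynal at −78 °C, and the two new centres need no control because one is oxidised in the next step and the other ends up sp2 in the pyranone.

Step 13
Reactants: 25 tert-butyl (6S,7S,8E,10R,11E,13R)-6,13-bis[(tert-butyldimethylsilyl)oxy]-3-hydroxy-2,7,8,10,12-pentamethyltetradeca-8,11-dien-4-ynoate
Product: 26 tert-butyl (6S,7S,8E,10R,11E,13R)-6,13-bis[(tert-butyldimethylsilyl)oxy]-2,7,8,10,12-pentamethyl-3-oxotetradeca-8,11-dien-4-ynoate (C2 of the ester chain configurationally labile)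
Conditions: Dess–Martin periodinane, NaHCO3, CH2Cl2, 0 °C → rt
Reagents that add atoms: none
Why: Dess–Martin oxidation of the propargylic β-hydroxy ester under buffered, base-free conditions should give the ynone ketoester without conjugate addition, over-oxidation being limited by using a small excess of oxidant.

Step 14
Reactants: 26 tert-butyl (6S,7S,8E,10R,11E,13R)-6,13-bis[(tert-butyldimethylsilyl)oxy]-2,7,8,10,12-pentamethyl-3-oxotetradeca-8,11-dien-4-ynoate
Product: 29 6-[(1S,2S,3E,5R,6E,8R)-1,8-bis[(tert-butyldimethylsilyl)oxy]-2,3,5,7-tetramethylnona-3,6-dien-1-yl]-4-hydroxy-3-methyl-2H-pyran-2-one, via vinylgold oxocarbenium 27 (not isolated), via pyran-2,4-dione tautomer 28 (not isolated)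
Conditions: Ph3PAuNTf2 (5 mol%), MeNO2/AcOH, rt
Reagents that add atoms: none
Why: The cationic gold centre of Ph3PAuNTf2 (monovalent gold) binds the C5≡C6 π-bond, the carbonyl oxygen of the tert-butyl ester adds to C6 anti to the metal to give vinylgold oxocarbenium 27, and fragmentation of the tert-butyl group as 2-methylpropene supplies the proton for protodeauration to dione 28, which enolises to 29. The closest known reaction type is the gold-catalysed cycloisomerisation of tert-butyl 3-oxoalk-4-ynoates to 4-hydroxy-2-pyranones. The pyranone ring (O1, C2–C6) is closed in the 6-endo-dig mode by the new O1–C6 bond. No stereocentre is created, the labile C3 centre becomes sp2, and since neither base nor a free triketo ester is involved the silyloxy-bearing C7 centre beside the ring should keep its configuration. The step needs 6-endo closure at C6 in preference to 5-exo closure at C5, which conjugation of the alkyne with the C4 ketone (C6 is the electron-poor β-carbon) and the geometry of the ketoester tether should secure. It also needs oxygen attack to outrun addition of the C9=C10 alkene to the activated alkyne, for which the conjugated, pre-organised carbonyl nucleophile and the acetic acid co-solvent (fast protodeauration) are relied on.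

Step 15
Reactants: 29 6-[(1S,2S,3E,5R,6E,8R)-1,8-bis[(tert-butyldimethylsilyl)oxy]-2,3,5,7-tetramethylnona-3,6-dien-1-yl]-4-hydroxy-3-methyl-2H-pyran-2-one
Product: 30 6-[(1S,2S,3E,5R,6E,8R)-1,8-bis[(tert-butyldimethylsilyl)oxy]-2,3,5,7-tetramethylnona-3,6-dien-1-yl]-4-methoxy-3-methyl-2H-pyran-2-one
Conditions: Me2SO4, K2CO3, acetone, rt
Reagents that add atoms: dimethyl sulfate, COS(=O)(=O)OC
Why: O-Alkylation of a vinylogous acid: the potassium pyronate reacts with dimethyl sulfate in acetone preferentially at the C4 oxygen, which should give the 4-methoxy-2-pyranone in preference to the 2-methoxy-4-pyranone isomer and leaves the silyl ethers intact.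

Step 16
Reactants: 30 6-[(1S,2S,3E,5R,6E,8R)-1,8-bis[(tert-butyldimethylsilyl)oxy]-2,3,5,7-tetramethylnona-3,6-dien-1-yl]-4-methoxy-3-methyl-2H-pyran-2-one
Product: 31 6-[(1S,2S,3E,5R,6E,8R)-1,8-dihydroxy-2,3,5,7-tetramethylnona-3,6-dien-1-yl]-4-methoxy-3-methyl-2H-pyran-2-one (target)
Conditions: HF·pyridine, pyridine, THF, 0 °C → rt
Reagents that add atoms: none
Why: Fluoride-mediated desilylation with pyridine-buffered HF·pyridine should free the C7 and C14 carbinols without ionising these allylic or pyranone-activated positions.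

Compound list
1 | (R)-4-benzyl-3-propanoyl-1,3-oxazolidin-2-one | CCC(=O)N1[C@H](Cc2ccccc2)COC1=O | starting material
2 | tiglic aldehyde, (E)-2-methylbut-2-enal | C/C=C(\C)C=O | starting material
3 | dibutylboron Z-enolate of 1 (not isolated) | C/C=C(\OB(CCCC)CCCC)N1[C@H](Cc2ccccc2)COC1=O | intermediate
4 | dibutylboron aldolate, O-dibutylboranyl derivative of 5 (not isolated) | C/C=C(\C)[C@H](OB(CCCC)CCCC)[C@@H](C)C(=O)N1[C@H](Cc2ccccc2)COC1=O | intermediate
5 | (R)-4-benzyl-3-[(2R,3R,4E)-3-hydroxy-2,4-dimethylhex-4-enoyl]-1,3-oxazolidin-2-one | C/C=C(\C)[C@H](O)[C@@H](C)C(=O)N1[C@H](Cc2ccccc2)COC1=O | intermediate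
6 | (2R,3R,4E)-3-hydroxy-N-methoxy-N,2,4-trimethylhex-4-enamide | C/C=C(\C)[C@H](O)[C@@H](C)C(=O)N(C)OC | intermediate
7 | 3-bromo-1-(trimethylsilyl)prop-1-yne | C[Si](C)(C)C#CCBr | starting material
8 | sodium alkoxide of 6 (not isolated) | C/C=C(\C)[C@H]([O-])[C@@H](C)C(=O)N(C)OC.[Na+] | intermediate
9 | (2R,3R,4E)-N-methoxy-N,2,4-trimethyl-3-{[3-(trimethylsilyl)prop-2-yn-1-yl]oxy}hex-4-enamide | C/C=C(\C)[C@H](OCC#C[Si](C)(C)C)[C@@H](C)C(=O)N(C)OC | intermediate
10 | aluminium hemiaminal, tetrahedral iBu2Al–O adduct of 9 at C1 (not isolated) | C/C=C(\C)[C@H](OCC#C[Si](C)(C)C)[C@@H](C)C(O[Al](CC(C)C)CC(C)C)N(C)OC | intermediate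
11 | (2R,3R,4E)-2,4-dimethyl-3-{[3-(trimethylsilyl)prop-2-yn-1-yl]oxy}hex-4-enal | C/C=C(\C)[C@H](OCC#C[Si](C)(C)C)[C@@H](C)C=O | intermediate
12 | 3-(triphenyl-λ5-phosphanylidene)butan-2-one | CC(=O)C(C)=P(c1ccccc1)(c1ccccc1)c1ccccc1 | starting material
13 | (3E,5S,6R,7E)-3,5,7-trimethyl-6-{[3-(trimethylsilyl)prop-2-yn-1-yl]oxy}nona-3,7-dien-2-one | C/C=C(\C)[C@H](OCC#C[Si](C)(C)C)[C@@H](C)/C=C(\C)C(C)=O | intermediate
14 | (2R,3E,5S,6R,7E)-3,5,7-trimethyl-6-{[3-(trimethylsilyl)prop-2-yn-1-yl]oxy}nona-3,7-dien-2-ol | C/C=C(\C)[C@H](OCC#C[Si](C)(C)C)[C@@H](C)/C=C(\C)[C@@H](C)O | intermediate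
15 | (2R,3E,5S,6R,7E)-2-[(tert-butyldimethylsilyl)oxy]-3,5,7-trimethyl-6-{[3-(trimethylsilyl)prop-2-yn-1-yl]oxy}nona-3,7-diene | C/C=C(\C)[C@H](OCC#C[Si](C)(C)C)[C@@H](C)/C=C(\C)[C@@H](C)O[Si](C)(C)C(C)(C)C | intermediate
16 | α-lithio ether, 15 lithiated at the O–CH2 carbon (not isolated) | C/C=C(\C)[C@H](OC([Li])C#C[Si](C)(C)C)[C@@H](C)/C=C(\C)[C@@H](C)O[Si](C)(C)C(C)(C)C | intermediate
17 | (3S,4S,5E,7R,8E,10R)-10-[(tert-butyldimethylsilyl)oxy]-4,5,7,9-tetramethyl-1-(trimethylsilyl)undeca-5,8-dien-1-yn-3-ol | C[Si](C)(C)C#C[C@@H](O)[C@@H](C)/C(C)=C/[C@@H](C)/C=C(\C)[C@@H](C)O[Si](C)(C)C(C)(C)C | intermediate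
18 | (3S,4S,5E,7R,8E,10R)-3,10-bis[(tert-butyldimethylsilyl)oxy]-4,5,7,9-tetramethyl-1-(trimethylsilyl)undeca-5,8-dien-1-yne | C[Si](C)(C)C#C[C@@H](O[Si](C)(C)C(C)(C)C)[C@@H](C)/C(C)=C/[C@@H](C)/C=C(\C)[C@@H](C)O[Si](C)(C)C(C)(C)C | intermediate
19 | (3S,4S,5E,7R,8E,10R)-3,10-bis[(tert-butyldimethylsilyl)oxy]-4,5,7,9-tetramethylundeca-5,8-dien-1-yne | C#C[C@@H](O[Si](C)(C)C(C)(C)C)[C@@H](C)/C(C)=C/[C@@H](C)/C=C(\C)[C@@H](C)O[Si](C)(C)C(C)(C)C | intermediate
20 | lithium acetylide of 19 (not isolated) | [Li]C#C[C@@H](O[Si](C)(C)C(C)(C)C)[C@@H](C)/C(C)=C/[C@@H](C)/C=C(\C)[C@@H](C)O[Si](C)(C)C(C)(C)C | intermediate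
21 | lithium hemiaminal alkoxide, adduct of 20 with DMF (not isolated) | CN(C)C(O[Li])C#C[C@@H](O[Si](C)(C)C(C)(C)C)[C@@H](C)/C(C)=C/[C@@H](C)/C=C(\C)[C@@H](C)O[Si](C)(C)C(C)(C)C | intermediate
22 | (4S,5S,6E,8R,9E,11R)-4,11-bis[(tert-butyldimethylsilyl)oxy]-5,6,8,10-tetramethyldodeca-6,9-dien-2-ynal | O=CC#C[C@@H](O[Si](C)(C)C(C)(C)C)[C@@H](C)/C(C)=C/[C@@H](C)/C=C(\C)[C@@H](C)O[Si](C)(C)C(C)(C)C | intermediate
23 | tert-butyl propanoate | CCC(=O)OC(C)(C)C | starting material
24 | lithium enolate of 23 (not isolated) | CC=C(O[Li])OC(C)(C)C | intermediate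
25 | tert-butyl (6S,7S,8E,10R,11E,13R)-6,13-bis[(tert-butyldimethylsilyl)oxy]-3-hydroxy-2,7,8,10,12-pentamethyltetradeca-8,11-dien-4-ynoate (C2/C3 epimers) | CC(C)(C)OC(=O)C(C)C(O)C#C[C@@H](O[Si](C)(C)C(C)(C)C)[C@@H](C)/C(C)=C/[C@@H](C)/C=C(\C)[C@@H](C)O[Si](C)(C)C(C)(C)C | intermediate
26 | tert-butyl (6S,7S,8E,10R,11E,13R)-6,13-bis[(tert-butyldimethylsilyl)oxy]-2,7,8,10,12-pentamethyl-3-oxotetradeca-8,11-dien-4-ynoate (C2 epimers) | CC(C)(C)OC(=O)C(C)C(=O)C#C[C@@H](O[Si](C)(C)C(C)(C)C)[C@@H](C)/C(C)=C/[C@@H](C)/C=C(\C)[C@@H](C)O[Si](C)(C)C(C)(C)C | intermediate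
27 | vinylgold oxocarbenium: six-membered ring closed at O1–C6, Ph3PAu on C5, tert-butyl still on the C2 oxygen, NTf2 counter-ion (not isolated) | CC1C(=O)C([Au-][P+](c2ccccc2)(c2ccccc2)c2ccccc2)=C([C@@H](O[Si](C)(C)C(C)(C)C)[C@@H](C)/C(C)=C/[C@@H](C)/C=C(\C)[C@@H](C)O[Si](C)(C)C(C)(C)C)OC1=[O+]C(C)(C)C.[N-](S(=O)(=O)C(F)(F)F)S(=O)(=O)C(F)(F)F | intermediate
28 | 3-methyl-6-substituted 2H-pyran-2,4(3H)-dione, keto tautomer of 29 (not isolated) | CC1C(=O)C=C([C@@H](O[Si](C)(C)C(C)(C)C)[C@@H](C)/C(C)=C/[C@@H](C)/C=C(\C)[C@@H](C)O[Si](C)(C)C(C)(C)C)OC1=O | intermediate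
29 | 6-[(1S,2S,3E,5R,6E,8R)-1,8-bis[(tert-butyldimethylsilyl)oxy]-2,3,5,7-tetramethylnona-3,6-dien-1-yl]-4-hydroxy-3-methyl-2H-pyran-2-one | Cc1c(O)cc([C@@H](O[Si](C)(C)C(C)(C)C)[C@@H](C)/C(C)=C/[C@@H](C)/C=C(\C)[C@@H](C)O[Si](C)(C)C(C)(C)C)oc1=O | intermediate
30 | 6-[(1S,2S,3E,5R,6E,8R)-1,8-bis[(tert-butyldimethylsilyl)oxy]-2,3,5,7-tetramethylnona-3,6-dien-1-yl]-4-methoxy-3-methyl-2H-pyran-2-one | COc1cc([C@@H](O[Si](C)(C)C(C)(C)C)[C@@H](C)/C(C)=C/[C@@H](C)/C=C(\C)[C@@H](C)O[Si](C)(C)C(C)(C)C)oc(=O)c1C | intermediate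
31 | 6-[(1S,2S,3E,5R,6E,8R)-1,8-dihydroxy-2,3,5,7-tetramethylnona-3,6-dien-1-yl]-4-methoxy-3-methyl-2H-pyran-2-one | COc1cc([C@@H](O)[C@@H](C)/C(C)=C/[C@@H](C)/C=C(\C)[C@@H](C)O)oc(=O)c1C | target

Total step count: 16. Longest linear sequence: 16 steps (1 and 2 to 31).

Steps most likely to fail

Step 14 (key step). The gold-activated alkyne may be intercepted by the C9=C10 alkene (enyne cycloisomerisation) instead of the ester oxygen, closure may stall at the vinylgold stage, and the acidic medium may erode the silyl ethers. Fallback: the ring is closed at the acyl end (O1–C2) by known chemistry. Starting from 26, pyrrolidine is added in conjugate fashion to the ynone (CH2Cl2, 0 °C) to give the enaminone, tert-butyl (6S,7S,8E,10R,11E,13R)-6,13-bis[(tert-butyldimethylsilyl)oxy]-2,7,8,10,12-pentamethyl-3-oxo-5-(pyrrolidin-1-yl)tetradeca-4,8,11-trienoate F1. Mild hydrolysis (aqueous oxalic acid, THF) should give the 3,5-dioxo ester F2. Heating in toluene at 110 °C should expel tert-butanol to give the acylketene F3, which closes onto the C6 enol oxygen and rejoins the route at 29. This passes through a triketo ester, so the C7 centre would have to be checked for epimerisation.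

Step 8. Incomplete discrimination between exo and endo placement of the alkynyl group in the envelope transition state would erode the anti relationship at C7/C8, and a competing [1,2]-shift would divert material. Fallback: C7 is set by catalyst-controlled reduction instead of by the rearrangement. Starting from 17 as the C7 epimer mixture, Dess–Martin oxidation gives the ynone, (4S,5E,7R,8E,10R)-10-[(tert-butyldimethylsilyl)oxy]-4,5,7,9-tetramethyl-1-(trimethylsilyl)undeca-5,8-dien-1-yn-3-one F4. Asymmetric transfer hydrogenation with RuCl[(S,S)-TsDPEN](p-cymene) in iPrOH should then return 17 with the (7S) configuration.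

Step 3. The sodium alkoxide of the β-hydroxy amide may fragment by retro-aldol reaction or epimerise C11 before it is alkylated, and the alkynylsilane may be partly cleaved by alkoxide. Fallback: the ether is made only after the carbonyl group has gone, at the cost of two more steps. Starting from 6, silylation (Et3SiCl, imidazole) gives the triethylsilyl ether F5, and iBu2AlH reduction gives the aldehyde F6. Wittig reaction with 12 gives the enone F7, and CBS reduction as in step 6 gives the allylic alcohol F8. TBSCl gives the bis-silyl ether F9, and selective cleavage of the triethylsilyl group (pyridinium p-toluenesulfonate, MeOH, 0 °C) gives the C10 alcohol F10. Williamson propargylation of F10 with NaH and 7 rejoins the route at 15.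

Further compounds
F1 | step 14 | tert-butyl (6S,7S,8E,10R,11E,13R)-6,13-bis[(tert-butyldimethylsilyl)oxy]-2,7,8,10,12-pentamethyl-3-oxo-5-(pyrrolidin-1-yl)tetradeca-4,8,11-trienoate | CC(C)(C)OC(=O)C(C)C(=O)C=C(N1CCCC1)[C@@H](O[Si](C)(C)C(C)(C)C)[C@@H](C)/C(C)=C/[C@@H](C)/C=C(\C)[C@@H](C)O[Si](C)(C)C(C)(C)C
F2 | step 14 | tert-butyl (6S,7S,8E,10R,11E,13R)-6,13-bis[(tert-butyldimethylsilyl)oxy]-2,7,8,10,12-pentamethyl-3,5-dioxotetradeca-8,11-dienoate | CC(C)(C)OC(=O)C(C)C(=O)CC(=O)[C@@H](O[Si](C)(C)C(C)(C)C)[C@@H](C)/C(C)=C/[C@@H](C)/C=C(\C)[C@@H](C)O[Si](C)(C)C(C)(C)C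
F3 | step 14 | (6S,7S,8E,10R,11E,13R)-6,13-bis[(tert-butyldimethylsilyl)oxy]-2,7,8,10,12-pentamethyltetradeca-1,8,11-triene-1,3,5-trione (acylketene) | CC(=C=O)C(=O)CC(=O)[C@@H](O[Si](C)(C)C(C)(C)C)[C@@H](C)/C(C)=C/[C@@H](C)/C=C(\C)[C@@H](C)O[Si](C)(C)C(C)(C)C
F4 | step 8 | (4S,5E,7R,8E,10R)-10-[(tert-butyldimethylsilyl)oxy]-4,5,7,9-tetramethyl-1-(trimethylsilyl)undeca-5,8-dien-1-yn-3-one | C[Si](C)(C)C#CC(=O)[C@@H](C)/C(C)=C/[C@@H](C)/C=C(\C)[C@@H](C)O[Si](C)(C)C(C)(C)C
F5 | step 3 | (2R,3R,4E)-N-methoxy-N,2,4-trimethyl-3-[(triethylsilyl)oxy]hex-4-enamide | C/C=C(\C)[C@H](O[Si](CC)(CC)CC)[C@@H](C)C(=O)N(C)OC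
F6 | step 3 | (2R,3R,4E)-2,4-dimethyl-3-[(triethylsilyl)oxy]hex-4-enal | C/C=C(\C)[C@H](O[Si](CC)(CC)CC)[C@@H](C)C=O
F7 | step 3 | (3E,5S,6R,7E)-3,5,7-trimethyl-6-[(triethylsilyl)oxy]nona-3,7-dien-2-one | C/C=C(\C)[C@H](O[Si](CC)(CC)CC)[C@@H](C)/C=C(\C)C(C)=O
F8 | step 3 | (2R,3E,5S,6R,7E)-3,5,7-trimethyl-6-[(triethylsilyl)oxy]nona-3,7-dien-2-ol | C/C=C(\C)[C@H](O[Si](CC)(CC)CC)[C@@H](C)/C=C(\C)[C@@H](C)O
F9 | step 3 | (2R,3E,5S,6R,7E)-2-[(tert-butyldimethylsilyl)oxy]-3,5,7-trimethyl-6-[(triethylsilyl)oxy]nona-3,7-diene | C/C=C(\C)[C@H](O[Si](CC)(CC)CC)[C@@H](C)/C=C(\C)[C@@H](C)O[Si](C)(C)C(C)(C)C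
F10 | step 3 | (2E,4R,5S,6E,8R)-8-[(tert-butyldimethylsilyl)oxy]-3,5,7-trimethylnona-2,6-dien-4-ol | C/C=C(\C)[C@H](O)[C@@H](C)/C=C(\C)[C@@H](C)O[Si](C)(C)C(C)(C)C
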